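Early on, the starting complex meets the incoming ligand, and what matters is the fate of each complex with one exchanged as it appears in solution.

starting complex 0.050 M; incoming ligand 0.150 M; time 2.5 d

    starting complex + incoming ligand ⇌ leaving ligand + complex with one exchanged (K1 = 11, k1 = 5.19 × 10⁻⁴ /M/s)
    complex with one exchanged + incoming ligand ⇌ leaving ligand + complex with two exchanged (K2 = 0.498, k2 = 5.37 × 10⁻⁴ /M/s)
    complex with two exchanged + incoming ligand ⇌ leaving ligand + complex with three exchanged (K3 = 16, k3 = 7.01 × 10⁻⁴ /M/s)
    crystals ⇌ complex with one exchanged, rate k4*(cs4 - [complex with one exchanged]) while solid is left; crystals form when [complex with one exchanged] > cs4 (cs4 = 0.80 mM, k4 = 3.57 × 10⁻⁴ /s)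
    complex with one exchanged + incoming ligand → over-reaction product (k5 = 8.39 × 10⁻⁵ /M/s)
    starting complex → decomposition product (k6 = 1.86 × 10⁻⁸ /s)

1. amount of complex with one exchanged and crystals together at 2.5 d, in percent of the starting complex charged
2. concentration of complex with one exchanged in solution at 2.5 d, in percent of saturation

I build this flask up by hand. On step 1's forward rate the starting complex halves in 0.10 d, far shorter than the 2.5 d allowed, so I count the whole charge as turned over and my number stands at 100 %.

Now I add what consumes the dissolved complex with one exchanged: steps 2 and 5. With incoming ligand held at its charge, each is pseudo-first-order, and together they make a drain of 9.31 × 10⁻⁵ /s. That is a half-life of 0.0861 d, much shorter than the run, so with these steps added my number drops far.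

Then I add the crystals. Well above saturation, the solution loses material to them at about 3.57 × 10⁻⁴ /s times its level, which is faster than the drain. Their quotient, 3.83, is my capture ratio: crystal loss over drain. A fraction ratio/(ratio + one) of what appears reaches the solid, so I commit to 79.3 % for the yield.

Last comes the rest. Once the feed has fallen off, dissolving crystals must replace what the solution loses, so I expect the solution just below saturation. My drain counts steps 2 and 5 forward only and at the charged ligand, which overstates the loss, so the same quotient gives a floor and not an estimate: the solution stands above 79.3 % of saturation.

The forecast says 80.4 % and 94.5 %, on the ground that “most of it crystallises”. Its yield lies above mine, and its saturation lies above my floor.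

The simulation gives 80.8 % and 96.1 %, so the forecast holds within its margins. The solid is the main reason for the yield: with saturation taken away, the yield falls from 80.8 % to 19.8 %. Its number left as it is, the forecast stops fitting about where the yield has moved 5 points: at 0.123 M or 0.177 M of incoming ligand, or at 0.0418 M or 0.0618 M of starting complex.

In the neighbour flask with 0.090 M of incoming ligand, the capture ratio becomes 6.39, a share of 86.5 %. That flask gives 90.6 %.

The numbers of this flask come from no measurement; the result is computed.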